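## Retrosynthetic overview

1. Target 9 ⇒ (R)-triol 7 + farnesylsilane 2: the ring-B aryl–C(quaternary) bond is made last, by catalytic enantioselective para-"reverse farnesylation" of the o-quinone of 7 (sets 3S).
2. 7 ⇒ aldehyde 6 by Dakin oxidation; the CHO is the latent third oxygen of ring B and keeps that ring inert while ring A is oxidised.
3. 6 ⇒ spiroketal 5 + 2: the same catalytic manifold on a masked 2-aryloxyphenoxenium ion (sets 3R, the first stereocentre).
4. 5 ⇒ 4 ⇒ 2,2'-oxydiphenol 3 (oxidative spiroketalisation; mono ortho-formylation); 2 ⇒ (2E,6E)-farnesol 1.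
5. No carbocycle is built: both benzene rings and the diaryl ether come from 3; the only ring formed is the temporary spiro-1,3-benzodioxole (step 3), opened again in step 4.

Assumption: 3 and 1 are bought; the sense of induction of the new catalytic step must be found by experiment, so "IDPi" stands for whichever catalyst antipode gives the 3R centre (step 4) or the 3S centre (step 6).

## Route

Step 1
Reactants: 1 (2E,6E)-farnesol
Product: 2 trimethyl[(2E,6E)-3,7,11-trimethyldodeca-2,6,10-trien-1-yl]silane
Conditions: (Me3Si)2 (1.3 equiv), Pd(BF4)2(MeCN)4 (5 mol%), DMSO/MeOH, 50 °C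
Reagents that add atoms: hexamethyldisilane, C[Si](C)(C)[Si](C)(C)C
Why: Pd-catalysed allylic C–OH silylation with a disilane goes through an η3-allyl-Pd species that takes silicon at the unhindered primary terminus, giving the linear allylsilane with the 2E geometry retained (checked by NOE, since E/Z purity later becomes ee).

Step 2
Reactants: 3 2,2'-oxydiphenol
Product: 4 2-hydroxy-3-(2-hydroxyphenoxy)benzaldehyde
Conditions: MgCl2, Et3N, (CH2O)n (limiting), MeCN, 80 °C, stopped at partial conversion; aq. HCl; 3 recovered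
Reagents that add atoms: paraformaldehyde (formaldehyde), C=O
Why: Magnesium-phenoxide-directed ortho-formylation (Casnati–Skattebøl) attacks only the free position ortho to OH, so mono-formylation desymmetrises 3 and places a CHO that is both the latent ring-B oxygen and a deactivator of that ring.

Step 3
Reactants: 4 2-hydroxy-3-(2-hydroxyphenoxy)benzaldehyde
Product: 5 (±)-6'-oxospiro[1,3-benzodioxole-2,1'-cyclohexa-2',4'-diene]-4-carbaldehyde
Conditions: PhI(OAc)2 (1.05 equiv), CF3CH2OH/CH2Cl2, −20 °C; cold aq. NaHCO3, short cold SiO2 plug, used at once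
Reagents that add atoms: none
Why: Hypervalent-iodine oxidative dearomatisation of the more electron-rich phenol (the other OH is formyl-conjugated and H-bonded), with ipso trapping by the neighbouring phenol oxygen, gives the o-quinone monoketal as a spiroketal; its racemic spiro centre is erased in step 4.

Step 4
Reactants: 5 (±)-6'-oxospiro[1,3-benzodioxole-2,1'-cyclohexa-2',4'-diene]-4-carbaldehyde; 2 trimethyl[(2E,6E)-3,7,11-trimethyldodeca-2,6,10-trien-1-yl]silane
Product: 6 2-hydroxy-3-{2-hydroxy-5-[(3R,6E)-3,7,11-trimethyldodeca-1,6,10-trien-3-yl]phenoxy}benzaldehyde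
Conditions: chiral IDPi (confined imidodiphosphorimidate, 5 mol%) of the sense that gives (3R)-6, 2 (1.3 equiv), 4 Å MS, toluene/CH2Cl2, −78 °C; aq. NaHCO3
Reagents that add atoms: none
Why: Proposed new method: the strong confined chiral acid (H+, or Me3Si+ after turnover, paired with the IDPi anion) opens the ketal C–O bond to the formyl-flanked oxygen (better nucleofuge, poorer donor), giving a 2-aryloxyphenoxenium (O-aryl-o-quinonium)·IDPi– contact ion pair that is most electrophilic at C-3' of the dienone (para to C=O); the γ-carbon of the E-allylsilane attacks there in an open SE2' transition state (the fully substituted ketal carbon and the α-keto position do not compete for a tertiary nucleophilic carbon), Me3Si+ is lost and the 4H-dienone tautomerises to the phenol; because the 2E geometry already fixes methyl versus chain, the anion only has to select one alkene face, which sets the 3R quaternary centre; closest known reaction types are the Hosomi–Sakurai allylation, acid-promoted substitution of quinone monoketals by allylsilanes, chiral-acid-catalysed additions to oxocarbenium ions and the oxidative para-allylation of phenols.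

Step 5
Reactants: 6 2-hydroxy-3-{2-hydroxy-5-[(3R,6E)-3,7,11-trimethyldodeca-1,6,10-trien-3-yl]phenoxy}benzaldehyde
Product: 7 3-{2-hydroxy-5-[(3R,6E)-3,7,11-trimethyldodeca-1,6,10-trien-3-yl]phenoxy}benzene-1,2-diol
Conditions: 30% H2O2 (1.5 equiv), NaOH (2 equiv), THF/H2O, 0 °C, Ar; then 1 M HCl
Reagents that add atoms: hydrogen peroxide, OO
Why: Dakin oxidation (hydroperoxide addition to the o-hydroxy-aldehyde, aryl migration, formate hydrolysis) turns CHO into OH; alkaline H2O2 does not touch the isolated alkenes or the quaternary centre.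

Step 6
Reactants: 7 3-{2-hydroxy-5-[(3R,6E)-3,7,11-trimethyldodeca-1,6,10-trien-3-yl]phenoxy}benzene-1,2-diol; 2 trimethyl[(2E,6E)-3,7,11-trimethyldodeca-2,6,10-trien-1-yl]silane
Product: 9 3-{2-hydroxy-5-[(3R,6E)-3,7,11-trimethyldodeca-1,6,10-trien-3-yl]phenoxy}-5-[(3S,6E)-3,7,11-trimethyldodeca-1,6,10-trien-3-yl]benzene-1,2-diol (target), via o-quinone 8 (not isolated)
Conditions: Ag2O (2 equiv), MgSO4, CH2Cl2, 0 °C, filtered cold under Ar; then IDPi (5 mol%, whichever enantiomer delivers the 3S centre), 2 (1.5 equiv), −78 °C; aq. NH4Cl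
Reagents that add atoms: none
Why: Proposed new method: Ag2O oxidises only the catechol ring, and the chiral acid then protonates (or silylates) the more basic carbonyl of 8, the one that is a doubly vinylogous ester of the aryloxy group, giving a 2-hydroxy-6-aryloxyphenoxenium-type ion pair whose only open electrophilic site is C-5 (para to the central oxygen, both ortho positions carrying O); γ-selective SE2' attack of the allylsilane, loss of Me3Si+ and tautomerisation give the catechol, and the chosen catalyst enantiomer selects the other alkene face to set the 3S centre independently of the remote 3R centre; closest known reaction types are chiral-phosphoric-acid-catalysed conjugate arylation of quinones and Lewis-acid Sakurai conjugate allylation.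

## Compound list

1 | (2E,6E)-farnesol | OC/C=C(\C)CC/C=C(\C)CCC=C(C)C | starting material
2 | trimethyl[(2E,6E)-3,7,11-trimethyldodeca-2,6,10-trien-1-yl]silane | C[Si](C)(C)C/C=C(\C)CC/C=C(\C)CCC=C(C)C | intermediate
3 | 2,2'-oxydiphenol | Oc1ccccc1Oc1ccccc1O | starting material
4 | 2-hydroxy-3-(2-hydroxyphenoxy)benzaldehyde | O=Cc1cccc(Oc2ccccc2O)c1O | intermediate
5 | (±)-6'-oxospiro[1,3-benzodioxole-2,1'-cyclohexa-2',4'-diene]-4-carbaldehyde (racemic spiro centre) | O=C1C=CC=CC12Oc3cccc(C=O)c3O2 | intermediate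
6 | 2-hydroxy-3-{2-hydroxy-5-[(3R,6E)-3,7,11-trimethyldodeca-1,6,10-trien-3-yl]phenoxy}benzaldehyde | C=C[C@@](C)(CC/C=C(\C)CCC=C(C)C)c1ccc(O)c(Oc2cccc(C=O)c2O)c1 | intermediate
7 | 3-{2-hydroxy-5-[(3R,6E)-3,7,11-trimethyldodeca-1,6,10-trien-3-yl]phenoxy}benzene-1,2-diol | C=C[C@@](C)(CC/C=C(\C)CCC=C(C)C)c1ccc(O)c(Oc2cccc(O)c2O)c1 | intermediate
8 | 3-{2-hydroxy-5-[(3R,6E)-3,7,11-trimethyldodeca-1,6,10-trien-3-yl]phenoxy}cyclohexa-3,5-diene-1,2-dione | C=C[C@@](C)(CC/C=C(\C)CCC=C(C)C)c1ccc(O)c(OC2=CC=CC(=O)C2=O)c1 | intermediate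
9 | 3-{2-hydroxy-5-[(3R,6E)-3,7,11-trimethyldodeca-1,6,10-trien-3-yl]phenoxy}-5-[(3S,6E)-3,7,11-trimethyldodeca-1,6,10-trien-3-yl]benzene-1,2-diol | C=C[C@@](C)(CC/C=C(\C)CCC=C(C)C)c1ccc(O)c(Oc2cc([C@](C)(C=C)CC/C=C(\C)CCC=C(C)C)cc(O)c2O)c1 | target

## Step count and risks

Total steps: 6. Longest linear sequence: 5 (steps 2–6); step 1 is a one-step side branch whose product 2 is used in steps 4 and 6.

**Step 4 (proposed new step, first stereocentre).** Risks: the ketal may open the other way and give the isomeric ether; the silane may add to the aldehyde; the ee may be low. The fallback uses known chemistry, a copper-catalysed enantioselective SN2' allylic substitution with an aryl-aluminium reagent. It sets out from 4 (with 1 for the electrophile) and comes back at 7. NBS brominates the electron-rich ring para to its OH to give 3-(5-bromo-2-hydroxyphenoxy)-2-hydroxybenzaldehyde F5. Dakin oxidation gives 3-(5-bromo-2-hydroxyphenoxy)benzene-1,2-diol F6, and TBSCl/imidazole gives its tris-TBS ether F7. Br/Li exchange with n-BuLi and Et2AlCl give the aryl(diethyl)alane F8 in situ. Alcohol 1 with ClP(O)(OEt)2/pyridine gives diethyl (2E,6E)-farnesyl phosphate F9. A chiral sulfonate-NHC–copper catalyst joins F8 and F9 at the γ-carbon to give the tris-TBS ether of 7 F10, and TBAF releases 7.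

**Step 6 (proposed new step, second stereocentre).** Risks: the 3-aryloxy-o-quinone is labile; attack at a carbonyl carbon followed by [3,3] shift would give the linear farnesyl isomer; stereocontrol on this second ion pair may differ from step 4. The fallback uses known chemistry, a sterically controlled C–H borylation followed by copper-catalysed enantioselective allyl–aryl coupling of an arylboronate. It sets out from 7 and comes back at 9. TBSCl/imidazole gives the tris-TBS ether of 7 F10 (the same compound as in the step 4 fallback). Iridium-catalysed borylation ([Ir(OMe)(cod)]2, dtbpy, B2pin2) takes the only arene C–H not flanked by a substituent, C-5 of the catechol ring, giving the pinacol boronate F11; the hindered vinyl group is the main chemoselectivity concern. Chiral NHC–copper catalyst, NaOMe and the farnesyl phosphate F9 give the tris-TBS ether of 9 F12, and TBAF releases 9.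

**Step 3 (oxidative spiroketalisation).** Risks: 5 may dimerise by Diels–Alder reaction; oxidation may lead to a p-quinone or attack the wrong ring. The fallback replaces the spiroketal by an open-chain o-quinol acetate with ring B carried as a masked catechol. It sets out from 4 and comes back at 7. Dakin oxidation of 4 gives 3-(2-hydroxyphenoxy)benzene-1,2-diol F1. Carbonyldiimidazole closes the catechol to 4-(2-hydroxyphenoxy)-1,3-benzodioxol-2-one F2. Wessely acetoxylation (PhI(OAc)2, AcOH/CH2Cl2) gives racemic 6-oxo-1-[(2-oxo-1,3-benzodioxol-4-yl)oxy]cyclohexa-2,4-dien-1-yl acetate F3, which can ionise only by loss of acetate. The catalytic reverse farnesylation with 2 then gives 4-{2-hydroxy-5-[(3R,6E)-3,7,11-trimethyldodeca-1,6,10-trien-3-yl]phenoxy}-1,3-benzodioxol-2-one F4, and K2CO3/MeOH frees 7.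

## Further compounds

F1 | step 3 | 3-(2-hydroxyphenoxy)benzene-1,2-diol | Oc1ccccc1Oc1cccc(O)c1O
F2 | step 3 | 4-(2-hydroxyphenoxy)-1,3-benzodioxol-2-one | O=C1Oc2cccc(Oc3ccccc3O)c2O1
F3 | step 3 | (±)-6-oxo-1-[(2-oxo-1,3-benzodioxol-4-yl)oxy]cyclohexa-2,4-dien-1-yl acetate | CC(=O)OC1(Oc2cccc3OC(=O)Oc23)C=CC=CC1=O
F4 | step 3 | 4-{2-hydroxy-5-[(3R,6E)-3,7,11-trimethyldodeca-1,6,10-trien-3-yl]phenoxy}-1,3-benzodioxol-2-one | C=C[C@@](C)(CC/C=C(\C)CCC=C(C)C)c1ccc(O)c(Oc2cccc3OC(=O)Oc23)c1
F5 | step 4 | 3-(5-bromo-2-hydroxyphenoxy)-2-hydroxybenzaldehyde | O=Cc1cccc(Oc2cc(Br)ccc2O)c1O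
F6 | step 4 | 3-(5-bromo-2-hydroxyphenoxy)benzene-1,2-diol | Oc1ccc(Br)cc1Oc1cccc(O)c1O
F7 | step 4 | tris(tert-butyldimethylsilyl) ether of F6 | CC(C)(C)[Si](C)(C)Oc1ccc(Br)cc1Oc1cccc(O[Si](C)(C)C(C)(C)C)c1O[Si](C)(C)C(C)(C)C
F8 | step 4 | {3-[2,3-bis(tert-butyldimethylsilyloxy)phenoxy]-4-(tert-butyldimethylsilyloxy)phenyl}diethylaluminium | CC[Al](CC)c1ccc(O[Si](C)(C)C(C)(C)C)c(Oc2cccc(O[Si](C)(C)C(C)(C)C)c2O[Si](C)(C)C(C)(C)C)c1
F9 | step 4 | diethyl (2E,6E)-3,7,11-trimethyldodeca-2,6,10-trien-1-yl phosphate | CCOP(=O)(OCC)OC/C=C(\C)CC/C=C(\C)CCC=C(C)C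
F10 | step 4 | tris(tert-butyldimethylsilyl) ether of 7 | C=C[C@@](C)(CC/C=C(\C)CCC=C(C)C)c1ccc(O[Si](C)(C)C(C)(C)C)c(Oc2cccc(O[Si](C)(C)C(C)(C)C)c2O[Si](C)(C)C(C)(C)C)c1
F11 | step 6 | tris(tert-butyldimethylsilyl) ether of 7 with a pinacol boronate at C-5 of the catechol ring | C=C[C@@](C)(CC/C=C(\C)CCC=C(C)C)c1ccc(O[Si](C)(C)C(C)(C)C)c(Oc2cc(B3OC(C)(C)C(C)(C)O3)cc(O[Si](C)(C)C(C)(C)C)c2O[Si](C)(C)C(C)(C)C)c1
F12 | step 6 | tris(tert-butyldimethylsilyl) ether of 9 | C=C[C@@](C)(CC/C=C(\C)CCC=C(C)C)c1ccc(O[Si](C)(C)C(C)(C)C)c(Oc2cc([C@](C)(C=C)CC/C=C(\C)CCC=C(C)C)cc(O[Si](C)(C)C(C)(C)C)c2O[Si](C)(C)C(C)(C)C)c1
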